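## Structural features

The target is a p-terphenylquinone. A central 1,4-benzoquinone ring (ring B) carries two 4-hydroxyphenyl rings (rings A and C) on C2 and C5 and two acyloxy groups on C3 and C6, so each kind of substituent sits para to its twin and the molecule is C2-symmetric. Both acyl groups are the same (2Z,4S,5S)-4,5-epoxyhex-2-enoyl unit: a carboxyl carbon C1, a cis C2=C3 double bond, and a trans-disubstituted oxirane whose adjacent stereocentres C4 and C5 are both S, with the methyl group on C5. The four stereocentres are therefore two identical vicinal pairs, and the core has none. Several groups are fragile: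
- the two quinone enol esters are vinylogous mixed anhydrides and pass their acyl groups to hydroxide, alkoxides, amines or phenoxides;
- the oxiranes are allylic and open with acid, soft nucleophiles or zerovalent palladium;
- the Z-enoate isomerises under nucleophilic catalysis, and the free cis acid would attack its own oxirane at C4 to give a butenolide;
- the quinone oxidises phosphines and hydride donors.

The real difficulty is not the core. It lies in making the cis epoxy acid as one enantiomer without ever liberating a free cis γ-hydroxy or γ,δ-epoxy acid, and in attaching it twice to weakly nucleophilic hydroxyquinone oxygens next to two phenols. The key step uses the C3–C4 bond: C3 can be a cis-vinyl nucleophile, C4 can be an aldehyde carbon, and the methyl-bearing C5 next to it can carry a chlorine that first steers the addition and then leaves as the oxirane C5–O bond forms.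

## Logic of the disconnections

18 to 17. The two phenolic oxygens are given silyl groups (forward: cleavage of two aryl O–Si bonds). The reason is that free phenols, and above all phenoxide, compete for an activated acyl group and can take it from the enol esters. A silyl ether is the one phenol mask that comes off without acid, hydrogen, palladium or a strong nucleophile. The gain is a clean distinction between the four hydroxyls. The demand is a fluoride cleavage that is buffered, so that no phenoxide persists.

17 to 15 and two molecules of 8, through 16. The two ester bonds between C1 of each chain and the quinone oxygens are cut. This uses the symmetry, separates the achiral core from the chain, and puts all stereochemistry into one small fragment that is made once. The forward step must activate 8 without acid, without a nucleophilic catalyst and without excess base, and the leaving group of 16 must be a poorer nucleophile than the quinone enolate so that the acyl transfer does not run backwards.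

8 to 4 and 3, through 5, 6 and 7. The C3–C4 bond and the oxirane C5–O bond are cut. This is the strategic cut: it removes the ring and both stereocentres and leaves a three-carbon cis-vinyl donor and a three-carbon aldehyde with one stereocentre from the chiral pool. The forward step must add anti to the chlorine-bearing centre, keep the cis geometry of the vinyl metal, keep the aldehyde from enolising, and close the ring with inversion. The descriptors were followed through this sequence and are consistent: the (R)-chloride of 3 becomes (5R) in 7 and, after inversion, (5S) in 8, and anti addition gives (4S). No correction of the structures is needed. The precursor design is tightened in two ways. 4 is converted into its dry salt 5 before the exchange, so that no acidic proton is present when 6 forms. 3 is used in slight excess, so that no 6 survives to appear later as an acrylate impurity.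

3 to 2 to 1. Only the oxidation level of C1 of the three-carbon unit is changed. 3 is too labile and too volatile to store, whereas 1 is a stable commercial acid. The forward steps must avoid base throughout: base would close 2 to methyloxirane and would racemise 3.

15 to 13, through 14. Two aryl O–Si bonds are cut. The gain is that the differentiated core comes from the symmetrical tetrol. The forward step relies on the fact that silyl groups on the quinone oxygens are vinylogous silyl esters and hydrolyse far more easily than aryl silyl ethers.

13 to 12. The two quinone O–CH3 bonds are formed in the retrosynthetic sense, and the aryl silyl ethers are restored. The methoxy groups stand in for the quinone hydroxyls during the cross-coupling, where free hydroxyquinone anions would shut down oxidative addition. The forward hydrolysis needs hydroxide, which also removes the aryl silyl groups. That is accepted and repaired in the next step.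

12 to 10 and two molecules of 11. The two aryl–quinone C–C bonds are cut. This gives a symmetrical dihalide and a commercial boronic acid. The forward coupling must tolerate a quinone and must not expose it to free phenoxide, which is why 11 carries a silyl ether.

10 to 9. Two ring C–O bonds are cut. The forward substitution must stop at two methoxy groups and place them para, which the electronic deactivation after the first substitution should secure.

## Other disconnections considered

Alternative 1: The cut is made inside ring B, between a hydroxyl-bearing carbon and the neighbouring methoxy-bearing carbon of the hydroquinone A3. This leads back to the 4-alkenyl-4-hydroxycyclobutenone A2 and, through two organolithium additions, to dimethyl squarate A1. In the forward direction A2 is heated. A 4π-electrocyclic opening gives a dienylketene, the ketene carbon bonds to the terminal methoxy-bearing vinyl carbon in a 6π-electrocyclisation, and tautomerisation gives A3. Oxidation of A3 would give 12, so the alternative joins the chosen route before step 6.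
- In its favour: the ring is assembled without a transition metal, and the substitution pattern follows from the order in which the two nucleophiles are added to A1. The approach would also serve for cores with two different aryl groups, and on that flexibility it is the better plan. In mechanistic reliability it is the equal of the chosen one, because this pericyclic cascade is well behaved for such substrates.
- Against it here: the target core is symmetrical, so the programmability buys nothing. The 1-aryl-2-methoxyvinyl nucleophile must be made first. About five operations are needed from A1 to 12 (two additions, an acid-induced rearrangement to the aryl methoxy cyclobutenedione, thermolysis, oxidation) against two from 9.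
- Comparison: both plans deliver the same compound 12, and the side chain, the acylation and the end game are unchanged. The chosen plan is ahead in step economy.

Alternative 2: Ring B is cut at the two bonds that join each benzylic carbon to the carboxyl carbon of the other half, which gives two molecules of 4-hydroxyphenylpyruvic acid A4. In the forward direction an atromentin-synthetase-type enzyme adenylates A4, holds two units as thioesters and lets each enolised benzylic carbon attack the thioester carbon of the other. This releases the tetraketone tautomer of the quinone, A5, which is identical with 13.
- In its favour: one operation from a commercial keto acid in water, with no protecting groups, no halogenated quinone and no palladium. On step economy and atom economy up to 13 it is clearly the better route. Its ring-forming mechanism (two Claisen-type condensations at the correct oxidation level, with no separate oxidation) is also more direct than substitution, coupling and hydrolysis.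
- Against it: it needs the expressed and phosphopantetheinylated enzyme with its nucleotide cofactor, a dilute aqueous medium from which the sparingly soluble A5 must be recovered, and a throughput set by the enzyme. It allows no variation of the aryl groups.
- Comparison: it leaves every difficult part of the target as it is in the chosen plan, namely the stereodefined epoxy acid, the differentiation of the four hydroxyls and the two acylations. Only the first three core steps differ. The two are equal in structure (same compound), the enzyme is better in step count, and the chemical route is better in independence from biological infrastructure and in ease of scale.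

Alternative 3: The four oxirane C–O bonds are cut last. This leads back to the bis-dienoate A7, which would come from 15 and (2Z,4E)-hexa-2,4-dienoic acid A6. In the forward direction the dioxirane formed from the chiral ketone A9 (the enantiomer of the common sugar-derived epoxidation catalyst) and a stoichiometric peroxide would transfer oxygen to the distal, more electron-rich C4=C5 bond of each chain through the usual spiro transition state. The E geometry is carried into the trans oxirane, and the product A8 is identical with 17.
- In its favour: the acyl donor A6 has no oxirane and should be a more robust partner in the esterification than 8, and on that point the alternative is the better. All four stereocentres would come from a catalyst in one operation. A twofold reaction on one molecule also raises the enantiomeric purity of the main product, because wrong-face events are diverted into diastereomers.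
- Against it here: the epoxidation needs a buffered aqueous medium near pH 10 and an electrophilic oxidant, and the substrate carries two vinylogous anhydrides that hydroxide and carbonate are expected to cleave, a quinone and two silyloxyaryl rings. The 2Z double bond of A6 and A7 tends to isomerise to E, and A6 needs a stereoselective synthesis about as long as that of 8. Disubstituted E-olefins are among the less selective substrates for this catalyst, the diastereomers would have to be separated at the end, and A9 is the less accessible enantiomer.
- Comparison: the alternative uses reagent control late, on the most fragile intermediate. The chosen plan uses substrate control early, on a three-carbon aldehyde whose chlorine centre fixes the relative configuration by inversion. The step counts are about equal. The chosen plan is preferred because it places the stereochemical risk on a small fragment and never exposes the enol esters to aqueous base.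

Key step: step 3

Assumption: 4-(tert-butyldimethylsilyloxy)phenylboronic acid (11) is bought as such instead of being made from 4-hydroxyphenylboronic acid, and (R)-2-chloropropanoic acid (1) is available in high enantiomeric purity.

## Route

Step 1
Reactants: 1 (R)-2-chloropropanoic acid
Product: 2 (R)-2-chloropropan-1-ol
Conditions: LiAlH4, Et2O, 0 °C; then H2SO4 (1 M aq), 0 °C
Reagents that add atoms: none
Why: Hydride reduction of a carboxylic acid to the primary alcohol; the chlorine-bearing stereocentre takes no part, and the cold acidic work-up avoids the base-induced closure of the chlorohydrin to methyloxirane.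

Step 2
Reactants: 2 (R)-2-chloropropan-1-ol
Product: 3 (R)-2-chloropropanal
Conditions: DMP (1.2 equiv), CH2Cl2, 0 → 23 °C; pentane, filtration; cold bulb-to-bulb distillation into THF, stored at −78 °C
Reagents that add atoms: none
Why: Dess–Martin oxidation runs without amine base under neutral to weakly acidic conditions, so the enolisable chlorine-bearing centre should keep its configuration and no over-oxidation is expected; the volatile aldehyde is kept cold, free of chlorinated solvent, and used at once.

Step 3
Reactants: 4 (Z)-3-iodoacrylic acid; 3 (R)-2-chloropropanal
Product: 8 lithium (2Z,4S,5S)-4,5-epoxyhex-2-enoate, via lithium (Z)-3-iodoacrylate 5 (not isolated), via lithium (Z)-3-lithioacrylate 6 (not isolated), via dilithium (2Z,4S,5R)-5-chloro-4-oxidohex-2-enoate 7 (not isolated)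
Conditions: LiH (1.05 equiv), THF, 23 °C; Et2O, −100 °C, n-BuLi (1.0 equiv); 3 (1.15 equiv) in THF, −100 → −78 °C; then 23 °C; evaporation, trituration with Et2O/pentane
Reagents that add atoms: lithium hydride, [LiH] (supplies the lithium counter-ion of the salt)
Why: LiH first turns 4 into its dry lithium salt 5, so that n-BuLi is spent only on iodine–lithium exchange, which proceeds with retention at the sp2 carbon and gives the cis dianion 6 with no proton source that could reduce it to acrylate. At −100 °C 6 keeps its geometry and adds to the carbonyl group of 3 faster than it enolises it; the closest known reactions are the addition of alkenyllithium reagents to α-chloro aldehydes and the use of β-lithioacrylate dianions as cis-acrylate nucleophiles. The addition passes through the Cornforth (polar Felkin–Anh) arrangement, with the C–Cl and C=O dipoles opposed and the nucleophile entering past the hydrogen, so the configuration of the new carbinol carbon C4 is set by the chlorine-bearing centre and the anti alkoxide 7 forms. On warming, the alkoxide oxygen attacks C5 from the side opposite to chlorine in a 3-exo-tet closure, which forms the C5–O bond with inversion: the (R)-chloride becomes the (S)-configured C5, and the anti relationship becomes the trans oxirane with C4 also S. The Z double bond comes unchanged from 4. The step needs anti over syn addition, which the dipole control of the α-chlorine, the non-chelating lithium cation in THF and the low temperature should secure, and it needs the oxygen to close on C5 and not on the carboxyl carbon, which is ensured because that carbon is a carboxylate and no acid is added. The small excess of 3 consumes all of 6, and 8 is collected as the salt (with LiCl) after evaporation and trituration.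

Step 4
Reactants: 9 bromanil (tetrabromo-1,4-benzoquinone)
Product: 10 2,5-dibromo-3,6-dimethoxy-1,4-benzoquinone
Conditions: NaOMe (2.05 equiv), MeOH, 0 → 23 °C
Reagents that add atoms: sodium methoxide, [Na+].[O-]C
Why: Twofold addition–elimination (vinylic nucleophilic substitution) of methoxide on the haloquinone; the first methoxy group turns its half of the ring into a vinylogous ester, so the second substitution should go to the para carbon and give the 2,5-dibromo-3,6-dimethoxy pattern.

Step 5
Reactants: 10 2,5-dibromo-3,6-dimethoxy-1,4-benzoquinone; 11 4-(tert-butyldimethylsilyloxy)phenylboronic acid (2.4 equiv)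
Product: 12 2,5-bis[4-(tert-butyldimethylsilyloxy)phenyl]-3,6-dimethoxy-1,4-benzoquinone
Conditions: PdCl2(dppf) (5 mol %), K3PO4, 1,4-dioxane, 80 °C
Reagents that add atoms: none
Why: Double Suzuki–Miyaura coupling; the C–Br bonds of the bromoquinone are vinylogous acyl bromides that add readily to zerovalent palladium (formed in the flask from the divalent palladium precatalyst), the chelating dppf ligand is not free to attack the quinone, and the silyl ethers keep phenoxide away from the electrophilic ring.

Step 6
Reactants: 12 2,5-bis[4-(tert-butyldimethylsilyloxy)phenyl]-3,6-dimethoxy-1,4-benzoquinone
Product: 13 atromentin (2,5-dihydroxy-3,6-bis(4-hydroxyphenyl)-1,4-benzoquinone)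
Conditions: NaOH (2 M aq), MeOH/1,4-dioxane, 60 °C, N2; then HCl (1 M aq) to pH 2, filtration
Reagents that add atoms: sodium hydroxide, [Na+].[OH-]
Why: Hydroxide adds to the methoxy-bearing ring carbons and expels methoxide (hydrolysis of a vinylogous ester), and the same base cleaves the aryl silyl ethers; their loss is accepted here because the hydroxyquinone cannot be unmasked with base while they stay on.

Step 7
Reactants: 13 atromentin
Product: 15 2,5-bis[4-(tert-butyldimethylsilyloxy)phenyl]-3,6-dihydroxy-1,4-benzoquinone, via tetrakis(tert-butyldimethylsilyl) ether of atromentin 14 (not isolated)
Conditions: TBSCl (4.5 equiv), imidazole, DMF, 23 °C; then AcOH/THF/H2O (3:1:1), 23 °C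
Reagents that add atoms: tert-butyldimethylsilyl chloride, CC(C)(C)[Si](C)(C)Cl
Why: Imidazole-promoted silylation covers all four hydroxyls; the two quinone O–Si bonds are vinylogous silyl esters and should hydrolyse in dilute aqueous acetic acid, to which aryl tert-butyldimethylsilyl ethers are stable.

Step 8
Reactants: 8 lithium (2Z,4S,5S)-4,5-epoxyhex-2-enoate (2.4 equiv); 15 2,5-bis[4-(tert-butyldimethylsilyloxy)phenyl]-3,6-dihydroxy-1,4-benzoquinone
Product: 17 2,5-bis[4-(tert-butyldimethylsilyloxy)phenyl]-3,6-dioxocyclohexa-1,4-diene-1,4-diyl bis[(2Z,4S,5S)-4,5-epoxyhex-2-enoate], via 2,4,6-trichlorobenzoic mixed anhydride 16 (not isolated)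
Conditions: 8, 2,4,6-Cl3C6H2COCl (2.3 equiv), THF, 0 °C; then 15, Et3N (2.2 equiv), CH2Cl2, −20 → 0 °C
Reagents that add atoms: none
Why: Mixed-anhydride (Yamaguchi-type) esterification: the lithium carboxylate and the hindered aroyl chloride give 16 without added base, and the bis(triethylammonium) enolate of the hydroxyquinone, a vinylogous carboxylate, should attack the unhindered enoyl carbonyl and expel the weakly nucleophilic 2,4,6-trichlorobenzoate. No acid, no nucleophilic catalyst and no excess amine are present, which protects the oxiranes and the Z geometry.

Step 9
Reactants: 17 2,5-bis[4-(tert-butyldimethylsilyloxy)phenyl]-3,6-dioxocyclohexa-1,4-diene-1,4-diyl bis[(2Z,4S,5S)-4,5-epoxyhex-2-enoate]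
Product: 18 2,5-bis(4-hydroxyphenyl)-3,6-dioxocyclohexa-1,4-diene-1,4-diyl bis[(2Z,4S,5S)-4,5-epoxyhex-2-enoate] (target)
Conditions: TBAF (2.5 equiv), AcOH (3 equiv), THF, −20 → 0 °C
Reagents that add atoms: none
Why: Fluoride-induced cleavage of aryl silyl ethers; acetic acid protonates each phenoxide as it forms, so neither phenoxide nor free fluoride should attack the enol esters or the oxiranes.

## Compound list

1 | (R)-2-chloropropanoic acid | C[C@@H](Cl)C(=O)O | starting material
2 | (R)-2-chloropropan-1-ol | C[C@@H](Cl)CO | intermediate
3 | (R)-2-chloropropanal | C[C@@H](Cl)C=O | intermediate
4 | (Z)-3-iodoacrylic acid | OC(=O)/C=C\I | starting material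
5 | lithium (Z)-3-iodoacrylate (formed in the flask, not isolated) | [Li+].[O-]C(=O)/C=C\I | intermediate
6 | lithium (Z)-3-lithioacrylate (formed in the flask, not isolated) | [Li]/C=C\C(=O)[O-].[Li+] | intermediate
7 | dilithium (2Z,4S,5R)-5-chloro-4-oxidohex-2-enoate, the anti chlorohydrin alkoxide (formed in the flask, not isolated) | C[C@@H](Cl)[C@@H]([O-])/C=C\C(=O)[O-].[Li+].[Li+] | intermediate
8 | lithium (2Z,4S,5S)-4,5-epoxyhex-2-enoate, that is lithium (2Z)-3-[(2S,3S)-3-methyloxiran-2-yl]prop-2-enoate | C[C@@H]1O[C@H]1/C=C\C(=O)[O-].[Li+] | intermediate
9 | bromanil (tetrabromo-1,4-benzoquinone) | BrC1=C(Br)C(=O)C(Br)=C(Br)C1=O | starting material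
10 | 2,5-dibromo-3,6-dimethoxy-1,4-benzoquinone | COC1=C(Br)C(=O)C(OC)=C(Br)C1=O | intermediate
11 | 4-(tert-butyldimethylsilyloxy)phenylboronic acid | CC(C)(C)[Si](C)(C)Oc1ccc(B(O)O)cc1 | starting material
12 | 2,5-bis[4-(tert-butyldimethylsilyloxy)phenyl]-3,6-dimethoxy-1,4-benzoquinone | COC1=C(c2ccc(O[Si](C)(C)C(C)(C)C)cc2)C(=O)C(OC)=C(c2ccc(O[Si](C)(C)C(C)(C)C)cc2)C1=O | intermediate
13 | atromentin, 2,5-dihydroxy-3,6-bis(4-hydroxyphenyl)-1,4-benzoquinone | OC1=C(c2ccc(O)cc2)C(=O)C(O)=C(c2ccc(O)cc2)C1=O | intermediate
14 | 2,5-bis(tert-butyldimethylsilyloxy)-3,6-bis[4-(tert-butyldimethylsilyloxy)phenyl]-1,4-benzoquinone (formed in the flask, not isolated) | CC(C)(C)[Si](C)(C)OC1=C(c2ccc(O[Si](C)(C)C(C)(C)C)cc2)C(=O)C(O[Si](C)(C)C(C)(C)C)=C(c2ccc(O[Si](C)(C)C(C)(C)C)cc2)C1=O | intermediate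
15 | 2,5-bis[4-(tert-butyldimethylsilyloxy)phenyl]-3,6-dihydroxy-1,4-benzoquinone | OC1=C(c2ccc(O[Si](C)(C)C(C)(C)C)cc2)C(=O)C(O)=C(c2ccc(O[Si](C)(C)C(C)(C)C)cc2)C1=O | intermediate
16 | (2Z,4S,5S)-4,5-epoxyhex-2-enoic 2,4,6-trichlorobenzoic anhydride (formed in the flask, not isolated) | C[C@@H]1O[C@H]1/C=C\C(=O)OC(=O)c1c(Cl)cc(Cl)cc1Cl | intermediate
17 | 2,5-bis[4-(tert-butyldimethylsilyloxy)phenyl]-3,6-dioxocyclohexa-1,4-diene-1,4-diyl bis[(2Z,4S,5S)-4,5-epoxyhex-2-enoate] | C[C@@H]1O[C@H]1/C=C\C(=O)OC1=C(c2ccc(O[Si](C)(C)C(C)(C)C)cc2)C(=O)C(OC(=O)/C=C\[C@@H]2O[C@H]2C)=C(c2ccc(O[Si](C)(C)C(C)(C)C)cc2)C1=O | intermediate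
18 | 2,5-bis(4-hydroxyphenyl)-3,6-dioxocyclohexa-1,4-diene-1,4-diyl bis[(2Z,4S,5S)-4,5-epoxyhex-2-enoate] | C[C@@H]1O[C@H]1/C=C\C(=O)OC1=C(c2ccc(O)cc2)C(=O)C(OC(=O)/C=C\[C@@H]2O[C@H]2C)=C(c2ccc(O)cc2)C1=O | target

## Step count and risk

Total step count: 9.
Longest linear sequence: 6 steps (9 → 10 → 12 → 13 → 15 → 17 → 18, steps 4 to 9). The side-chain branch (1 → 2 → 3 → 8 → 17 → 18) has 5.

Least certain steps:

Step 3 (key step). Four things are most likely to go wrong. Facial selectivity in the addition may be insufficient, because the methyl group is a small discriminating substituent, and syn addition would carry through to the cis oxirane. The basic vinyllithium may enolise the aldehyde, with loss of configuration. The lithium alkoxide may close slowly in THF. On long standing the neighbouring carboxylate may open the oxirane with lithium assistance. The product is a salt and cannot be chromatographed, so stereochemical impurities would be carried forward.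

The fallback sets out from 3 and replaces the cis-vinyl dianion by an alkyne. The lithium acetylide of ethyl propiolate (LiN(SiMe3)2, THF, −78 °C, quenched cold with AcOH) should add anti to give ethyl (4S,5R)-5-chloro-4-hydroxyhex-2-ynoate F1. This compound cannot lactonise because the alkyne is linear, and it can be freed of the syn isomer by chromatography. Cs2CO3 in MeCN at 0 °C should close it to ethyl (4S,5S)-4,5-epoxyhex-2-ynoate F2. Partial hydrogenation over Pd/CaCO3 poisoned with Pb(OAc)2 in the presence of quinoline should give ethyl (2Z,4S,5S)-4,5-epoxyhex-2-enoate F3. One equivalent of LiOH in THF/H2O at 0 °C followed by freeze-drying returns to the route at 8. The detour is three steps longer, but every intermediate is neutral and can be purified.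

Step 8. The second acylation may be slow or incomplete, because the enolate of the mono-ester is a poorer nucleophile. The acyl transfer may reverse. The Z double bond of the activated acyl species may isomerise through reversible conjugate addition of chloride or amine, and chloride may open the oxirane with lithium assistance.

The fallback sets out from 15 and inverts the polarity. (COCl)2 with catalytic DMF in CH2Cl2 converts the hydroxyquinone into its vinylogous acid chloride, 2,5-dichloro-3,6-bis[4-(tert-butyldimethylsilyloxy)phenyl]-1,4-benzoquinone F4. The carboxylate 8 then serves as the nucleophile in DMF at 0 °C and displaces both chlorides by addition–elimination. This returns to the route at 17 without any activated derivative of the epoxy acid having been made.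

Step 9. Acyl transfer from the enol esters to transient phenoxide, to fluoride or to acetate, and opening of the oxiranes by fluoride, are the likely failures.

The fallback removes the protecting groups from the plan and makes no new compound (F0). It sets out from 13, which is converted with two equivalents of Et3N in DMF at −40 °C into the bis(triethylammonium) salt of its two quinone hydroxyls. These should be several pKa units more acidic than the phenols. The salt is treated with 16, prepared from 8 as in step 8. The route is rejoined at 18, and steps 7 and 9 fall away. The price is a selectivity that rests only on the acidity difference.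

Step 2. Loss of configuration by enolisation during oxidation or isolation, hydrate and oligomer formation, and loss of the volatile aldehyde on concentration are the likely failures.

The fallback sets out from 1 and reaches the aldehyde by partial reduction instead of oxidation. Coupling with MeNH(OMe)·HCl (EDC·HCl, N-methylmorpholine, CH2Cl2, 0 °C) gives (R)-2-chloro-N-methoxy-N-methylpropanamide F5, which is stable and can be stored and checked for enantiomeric purity. Reduction with i-Bu2AlH in THF at −78 °C gives a chelated aluminium aminal that releases the aldehyde only on cold aqueous tartrate work-up. The dried ether extract is used directly in step 3, so the route is rejoined at 3.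

## Further compounds

F1 | step 3 | ethyl (4S,5R)-5-chloro-4-hydroxyhex-2-ynoate | C[C@@H](Cl)[C@@H](O)C#CC(=O)OCC
F2 | step 3 | ethyl (4S,5S)-4,5-epoxyhex-2-ynoate | C[C@@H]1O[C@H]1C#CC(=O)OCC
F3 | step 3 | ethyl (2Z,4S,5S)-4,5-epoxyhex-2-enoate | C[C@@H]1O[C@H]1/C=C\C(=O)OCC
F4 | step 8 | 2,5-dichloro-3,6-bis[4-(tert-butyldimethylsilyloxy)phenyl]-1,4-benzoquinone | ClC1=C(c2ccc(O[Si](C)(C)C(C)(C)C)cc2)C(=O)C(Cl)=C(c2ccc(O[Si](C)(C)C(C)(C)C)cc2)C1=O
F0 | step 9 | none | none
F5 | step 2 | (R)-2-chloro-N-methoxy-N-methylpropanamide | C[C@@H](Cl)C(=O)N(C)OC
A1 | alternative 1 | dimethyl squarate | COC1=C(OC)C(=O)C1=O
A2 | alternative 1 | 4-hydroxy-3-methoxy-4-{2-methoxy-1-[4-(tert-butyldimethylsilyloxy)phenyl]ethenyl}-2-[4-(tert-butyldimethylsilyloxy)phenyl]cyclobut-2-en-1-one (racemic, either alkene geometry) | COC=C(c1ccc(O[Si](C)(C)C(C)(C)C)cc1)C1(O)C(OC)=C(c2ccc(O[Si](C)(C)C(C)(C)C)cc2)C1=O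
A3 | alternative 1 | 2,5-bis[4-(tert-butyldimethylsilyloxy)phenyl]-3,6-dimethoxybenzene-1,4-diol | COc1c(O)c(-c2ccc(O[Si](C)(C)C(C)(C)C)cc2)c(OC)c(O)c1-c1ccc(O[Si](C)(C)C(C)(C)C)cc1
A4 | alternative 2 | 4-hydroxyphenylpyruvic acid | O=C(O)C(=O)Cc1ccc(O)cc1
A5 | alternative 2 | atromentin (identical with 13) | OC1=C(c2ccc(O)cc2)C(=O)C(O)=C(c2ccc(O)cc2)C1=O
A6 | alternative 3 | (2Z,4E)-hexa-2,4-dienoic acid | C/C=C/C=C\C(=O)O
A7 | alternative 3 | 2,5-bis[4-(tert-butyldimethylsilyloxy)phenyl]-3,6-dioxocyclohexa-1,4-diene-1,4-diyl bis[(2Z,4E)-hexa-2,4-dienoate] | C/C=C/C=C\C(=O)OC1=C(c2ccc(O[Si](C)(C)C(C)(C)C)cc2)C(=O)C(OC(=O)/C=C\C=C\C)=C(c2ccc(O[Si](C)(C)C(C)(C)C)cc2)C1=O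
A8 | alternative 3 | bis(tert-butyldimethylsilyl) ether of the target (identical with 17) | C[C@@H]1O[C@H]1/C=C\C(=O)OC1=C(c2ccc(O[Si](C)(C)C(C)(C)C)cc2)C(=O)C(OC(=O)/C=C\[C@@H]2O[C@H]2C)=C(c2ccc(O[Si](C)(C)C(C)(C)C)cc2)C1=O
A9 | alternative 3 | 1,2:4,5-di-O-isopropylidene-β-L-erythro-2,3-hexodiulo-2,6-pyranose (enantiomer of the common Shi epoxidation ketone) | CC1(C)OC[C@]2(O1)OC[C@@H]3OC(C)(C)O[C@@H]3C2=O
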